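No rate constant is given for this flask, so I ask first what its books must look like at the end, and then how near that end it has come by 2.5 d.

| flask | starting material | reagent in the second phase | protic impurity | remark | time | volume of the second phase over the first |
|---|---|---|---|---|---|---|
| north | 0.13 M | 0.30 M | 4 mM | run made earlier |  |  |
| north-east | 0.30 M | 0.30 M | 4 mM | run made earlier |  |  |
| south | 0.20 M | 0.45 M | 4 mM | run made earlier |  |  |
| flask | 0.20 M | 0.300 M | 4.00 mM |  | 2.5 d | 0.25 |

| run | time / h | target / % | starting material / % |
|---|---|---|---|
| north | 5.00 | 23.4 | 67.6 |
| north | 10.0 | 42.1 | 45.4 |
| north | 15.0 | 54.3 | 30.2 |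
| north | 20.0 | 64.8 | 19.9 |
| north | 25.0 | 68.7 | 15.1 |
| north | 30.0 | 71.5 | 11.4 |
| north | 40.0 | 78.5 | 4.2 |
| north-east | 5.00 | 22.2 | 72.5 |
| north-east | 10.0 | 38.4 | 49.1 |
| north-east | 15.0 | 49.8 | 37.3 |
| north-east | 20.0 | 55.0 | 28.5 |
| north-east | 25.0 | 59.4 | 23.5 |
| north-east | 30.0 | 63.9 | 17.5 |
| north-east | 40.0 | 68.2 | 11.1 |
| south | 3.00 | 16.7 | 78.8 |
| south | 5.00 | 31.6 | 60.6 |
| south | 10.0 | 54.0 | 35.2 |
| south | 20.0 | 73.9 | 12.9 |
| south | 40.0 | 83.2 | 3.5 |

(each reading ± 1 percentage point)

- in the second phase: reagent in the second phase; everything else is in the first
- charges count per volume of the first phase; a concentration in a rate is the amount of a species over the volume of its own phase; every rate counts per litre of the first phase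
- the numbers in the tables scatter by 1 percentage point (one standard deviation)
- the earlier runs hold the two phases in the same ratio of volumes as the flask asked about
- what has gone from starting material into another species counts as reacted, even if it can come back

* how much target there is at 2.5 d, in percent of the starting material charged
* part of the starting material charged that has reacted at 2.5 d

I keep the ledger in starting material, the limiting reagent for target, since the flask charges 0.20 M of it against 0.300 M of reagent in the second phase, each per litre of the first phase. The first entry comes from the readings at 40.0 h: the north run holds 0.819 of its reacted starting material as target and the north-east run 0.767, and the flask's charge lies 0.412 of the way from the first to the second, which gives 0.798; this S, the selectivity, target formed per starting material reacted, is what I carry. The second entry is what stays behind: interpolating the same way, I estimate 7.04% starting material for the flask at that reading time, and the north and north-east readings from 20.0 h onward give, weighted the same way, an apparent first-order constant of 0.0652 h⁻¹, so I expect 1.91% left at 2.5 d and 98.1% reacted. The books close with 78.3% target, 1.91% left and 19.8% reacted to something else, of which the protic impurity, if it takes starting material mole for mole, claims 2.00%.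

The forecast says 77% target and 97% reacted, each a little below mine, and its reckoning for the flask begins by “interpolating between north and north-east”. The simulation gives 77.6% target and 96.5% reacted.

    starting material + reagent in the reaction phase → target (k = 9.50 × 10⁻⁵ L mol⁻¹ s⁻¹)
    starting material ⇌ dormant form (K = 3.00, k = 3.90 × 10⁻⁶ s⁻¹)
    target → over-reaction product (k = 3.50 × 10⁻⁸ s⁻¹)
    starting material + protic impurity → quenched substrate (k = 0.00320 L mol⁻¹ s⁻¹)
    reagent in the reaction phase ⇌ reagent in the second phase, rate k5*([reagent in the reaction phase] - [reagent in the second phase]/K5) per volume of the first phase (partition coefficient = 0.760, kL = 2.70 × 10⁻⁵ s⁻¹)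

In this flask at 2.5 d target over reacted comes to 0.804, against my 0.798 from the readings, with 16.4% standing as dormant form, 2.00% as quenched substrate and 0.454% as over-reaction product. At 0.0545 d the forward step to dormant form has a half-life of 2.1 d, shorter than the 12 d of the step to quenched substrate, and at 2.50 d the step to target uses starting material 2.9 times as fast as that forward step. Carried to the same flask read at 25 h, where 82.4% has reacted, S gives 65.8% target, and that flask holds 65.2%.

(The data come from a simulation on assumed constants; scatter was added.)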